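**Retrosynthetic overview**

1. Feature: ring B carries five contiguous substituents: C1' (bonded to C2 of ring C), the C3' hydroxyl, C4'–O and C5'–CH2 (both in the fused 2,2-dimethyldihydropyran) and the C6' prenyl group. They map onto a dihydropyran-fused 3-alkoxyfuran, whose ring oxygen becomes the C3' hydroxyl, plus a two-carbon alkyne that supplies C1' and C2'.
2. Last disconnection: ring C, by C-acylation of a ring A alpha-(methoxymethoxy) ketone with the ring B methyl ester (C2–C3), O1–C2 cyclodehydration and MOM removal.
3. Key disconnection: ring B, by [4+2] cycloaddition of the furopyran with methyl propiolate (forms C2'–C3' and C1'–C6') and opening of the oxygen bridge; the C6' chain travels as allyl and is made prenyl by cross-metathesis.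
4. Fragments: furopyran from tetronic acid (acid annulation with 2-methylbut-3-en-2-ol, then allyl Grignard addition and dehydration); ring A ketone from 2,4,6-trihydroxyacetophenone (para-O-prenylation, Claisen rearrangement to the 1,1-dimethylallyl group, MOM protection, Rubottom oxidation).
5. Ring order: dihydropyran, furan, benzene ring B, pyranone ring C; ring A is bought.

Key step: step 3

Remark: the ring B prenyl group is carried through the cycloaddition as an allyl group, because an allyl Grignard reagent adds to the lactone without the alpha/gamma ambiguity of a prenyl metal; all chiral intermediates are racemic and the target has no stereocentre.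

**Route**

Step 1
Reactants: 1 tetronic acid; 2 2-methylbut-3-en-2-ol
Product: 4 2,2-dimethyl-2,3,4,7-tetrahydro-5H-furo[3,4-b]pyran-5-one, via C-prenyl tetronic acid 3 (not isolated)
Conditions: TsOH·H2O (10 mol%), 1,4-dioxane, 80 °C, slow addition of 2
Reagents that add atoms: none
Why: Acid ionises the tertiary allylic alcohol to the dimethylallyl cation, which alkylates the enol carbon C3 of tetronic acid at its CH2 terminus (Friedel–Crafts-type C-prenylation of a cyclic 1,3-dicarbonyl compound), and the C4 enol oxygen then adds in the Markovnikov sense to the trisubstituted alkene to close the dihydropyran, the conjugated 4-alkoxybutenolide being the more stable enol ether under these equilibrating conditions.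

Step 2
Reactants: 4 2,2-dimethyl-2,3,4,7-tetrahydro-5H-furo[3,4-b]pyran-5-one; 5 allylmagnesium bromide
Product: 7 2,2-dimethyl-5-(prop-2-enyl)-3,4-dihydro-2H-furo[3,4-b]pyran, via lactol 6 (not isolated)
Conditions: CH2=CHCH2MgBr (1.1 equiv), THF, −78 °C; aq NH4Cl; then PPTS (5 mol%), 4 Å MS, CH2Cl2, 0 °C; filtered through basic Al2O3 and used at once
Reagents that add atoms: none
Why: 1,2-Addition of the Grignard reagent to the lactone carbonyl should stop at the magnesium lactolate at low temperature, and the resulting 2,5-dihydrofuran-2-ol loses water under weak acid through its ring oxocarbenium ion and a proton from C7 to become the aromatic furan (butenolide-to-furan conversion), the racemic lactol centre of 6 being destroyed.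

Step 3
Reactants: 7 2,2-dimethyl-5-(prop-2-enyl)-3,4-dihydro-2H-furo[3,4-b]pyran; 8 methyl propiolate
Product: 10 methyl 8-hydroxy-2,2-dimethyl-5-(prop-2-enyl)chroman-6-carboxylate, via oxanorbornadiene 9 (not isolated)
Conditions: methyl propiolate (3 equiv), PhMe, 80 °C, sealed tube, Ar; then PPTS (5 mol%), CH2Cl2, rt
Reagents that add atoms: none
Why: The electron-rich 3-alkoxyfuran of 7 adds across the alkyne of 8 in a normal-demand [4+2] cycloaddition to give the 7-oxanorbornadiene 9; the dihydropyran oxygen then pushes through C4a=C8a (future C5'=C4') to break the bridge C–O bond at the allyl-bearing bridgehead (future C6'), and loss of the proton at the other bridgehead (future C3') gives the phenol. The closest known reaction type is the Diels–Alder reaction of furans with acetylenic esters followed by isomerisation of the oxanorbornadiene to a phenol, which runs most easily with 3-alkoxyfurans. Ring B is closed by intermolecular [4+2] cycloaddition, which forms C2'–C3' and C1'–C6', and becomes aromatic by bridge opening, so the furan oxygen survives as the C3' hydroxyl. The two bridgehead stereocentres of 9 form as a racemic pair fixed by the bicycle and both vanish on aromatisation, so no stereocentre needs control. The step needs one orientation of the alkyne and one direction of bridge opening: the unsubstituted furan carbon next to the alkoxy-bearing carbon is the most nucleophilic terminus (the 2-alkyl group reinforces this) and bonds to the electrophilic beta-carbon of the propiolate, so the ester carbon bonds to the allyl-bearing carbon, and the same ring oxygen stabilises only the cation formed by C6'–O cleavage. The weak acid at the end only completes the proton transfer if the bridged adduct persists.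

Step 4
Reactants: 10 methyl 8-hydroxy-2,2-dimethyl-5-(prop-2-enyl)chroman-6-carboxylate; 11 2-methylbut-2-ene
Product: 12 methyl 8-hydroxy-2,2-dimethyl-5-(3-methylbut-2-enyl)chroman-6-carboxylate
Conditions: second-generation Grubbs catalyst RuCl2(H2IMes)(PCy3)(=CHPh) (5 mol%), 2-methylbut-2-ene/CH2Cl2 1:1, 40 °C
Reagents that add atoms: none
Why: Olefin cross-metathesis between the monosubstituted allyl group and a large excess of the trisubstituted alkene exchanges the terminal CH2 for an isopropylidene unit and releases propene, the standard way to turn an aryl allyl group into a prenyl group, while ester, phenol and chroman are inert to the ruthenium carbene.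

Step 5
Reactants: 12 methyl 8-hydroxy-2,2-dimethyl-5-(3-methylbut-2-enyl)chroman-6-carboxylate
Product: 13 methyl 8-(methoxymethoxy)-2,2-dimethyl-5-(3-methylbut-2-enyl)chroman-6-carboxylate
Conditions: MOMCl (1.5 equiv), i-Pr2NEt (2 equiv), CH2Cl2, 0 °C to rt
Reagents that add atoms: chloromethyl methyl ether (MOMCl), COCCl
Why: Williamson-type O-alkylation of the phenol by the alpha-chloro ether masks the acidic C3' hydroxyl before the strongly basic condensation, and neither the ester nor the prenyl alkene reacts.

Step 6
Reactants: 14 2,4,6-trihydroxyacetophenone; 15 3-methylbut-2-en-1-ol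
Product: 16 1-[2,6-dihydroxy-4-(3-methylbut-2-enyloxy)phenyl]ethanone
Conditions: PPh3 (1.05 equiv), DIAD (1.05 equiv), THF, 0 °C to rt
Reagents that add atoms: none
Why: Mitsunobu etherification alkylates the most acidic, non-hydrogen-bonded para hydroxyl, whereas the two ortho hydroxyls are chelated to the ketone and react more slowly, and the neutral conditions avoid the C-alkylation that phloroglucinol phenoxides show with prenyl halides.

Step 7
Reactants: 16 1-[2,6-dihydroxy-4-(3-methylbut-2-enyloxy)phenyl]ethanone
Product: 18 1-[2,4,6-trihydroxy-3-(2-methylbut-3-en-2-yl)phenyl]ethanone, via dienone 17 (not isolated)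
Conditions: PhNEt2, 170 °C, sealed tube, Ar
Reagents that add atoms: none
Why: Aromatic Claisen rearrangement: the [3,3] shift delivers the dimethyl-substituted allyl terminus to the ortho carbon, the two ortho positions being equivalent by symmetry and the para position being blocked by the acetyl group, and enolisation of the racemic dienone 17 restores the phenol.

Step 8
Reactants: 18 1-[2,4,6-trihydroxy-3-(2-methylbut-3-en-2-yl)phenyl]ethanone
Product: 19 1-[2-hydroxy-4,6-bis(methoxymethoxy)-3-(2-methylbut-3-en-2-yl)phenyl]ethanone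
Conditions: MOMCl (2.2 equiv), i-Pr2NEt (3 equiv), CH2Cl2, 0 °C
Reagents that add atoms: chloromethyl methyl ether (MOMCl), COCCl
Why: MOM ether formation should take the non-chelated para hydroxyl first and then the C6 hydroxyl, which has a hydrogen neighbour, whereas the C2 hydroxyl is chelated to the ketone and wedged between the acyl and the tertiary alkyl group, so the phenol that will become O1 next to C8 stays free.

Step 9
Reactants: 19 1-[2-hydroxy-4,6-bis(methoxymethoxy)-3-(2-methylbut-3-en-2-yl)phenyl]ethanone
Product: 22 2-hydroxy-1-[2-hydroxy-4,6-bis(methoxymethoxy)-3-(2-methylbut-3-en-2-yl)phenyl]ethanone, via bis-silyl enol ether 20 (not isolated), via silyloxy ketone 21 (not isolated)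
Conditions: LiN(SiMe3)2 (2.3 equiv), Me3SiCl (2.5 equiv), THF, −78 to 0 °C; mCPBA (1.05 equiv), NaHCO3, CH2Cl2, −20 °C; 10% aq citric acid, THF, 0 °C
Reagents that add atoms: 3-chloroperbenzoic acid (mCPBA), OOC(=O)c1cccc(Cl)c1
Why: Rubottom oxidation: the silyl enol ether is epoxidised far faster than the hindered monosubstituted vinyl group, the silyloxy epoxide opens with 1,4-silyl shift to the alpha-silyloxy ketone, and mild aqueous acid removes both trimethylsilyl groups without touching the MOM ethers.

Step 10
Reactants: 22 2-hydroxy-1-[2-hydroxy-4,6-bis(methoxymethoxy)-3-(2-methylbut-3-en-2-yl)phenyl]ethanone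
Product: 23 1-[2-hydroxy-4,6-bis(methoxymethoxy)-3-(2-methylbut-3-en-2-yl)phenyl]-2-(methoxymethoxy)ethanone
Conditions: MOMCl (1.2 equiv), i-Pr2NEt (2 equiv), CH2Cl2, 0 °C
Reagents that add atoms: chloromethyl methyl ether (MOMCl), COCCl
Why: MOM ether formation is selective for the unhindered primary alcohol over the chelated, doubly flanked phenol and gives the alpha-alkoxy ketone that carries the future C3 oxygen.

Step 11
Reactants: 23 1-[2-hydroxy-4,6-bis(methoxymethoxy)-3-(2-methylbut-3-en-2-yl)phenyl]-2-(methoxymethoxy)ethanone; 13 methyl 8-(methoxymethoxy)-2,2-dimethyl-5-(3-methylbut-2-enyl)chroman-6-carboxylate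
Product: 24 1-[2-hydroxy-4,6-bis(methoxymethoxy)-3-(2-methylbut-3-en-2-yl)phenyl]-2-(methoxymethoxy)-3-[8-(methoxymethoxy)-2,2-dimethyl-5-(3-methylbut-2-enyl)chroman-6-yl]propane-1,3-dione (racemic)
Conditions: LiN(SiMe3)2 (3.5 equiv), THF, −78 °C; then 13, warm to 40 °C; aq NH4Cl
Reagents that add atoms: none
Why: Crossed Claisen condensation: excess amide base forms the phenoxide–enolate dianion of 23, whose enolate carbon attacks the non-enolisable methyl ester, and deprotonation of the beta-diketone by the third equivalent of base drives the equilibrium, the new CH(OMOM) centre being racemic and removed in step 12.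

Step 12
Reactants: 24 the beta-diketone of step 11
Product: 26 3,5,7-tris(methoxymethoxy)-2-[8-(methoxymethoxy)-2,2-dimethyl-5-(3-methylbut-2-enyl)chroman-6-yl]-8-(2-methylbut-3-en-2-yl)-4H-chromen-4-one, via hemiketal 25 (not isolated)
Conditions: PPTS (0.3 equiv), 4 Å MS, PhMe, 60 °C
Reagents that add atoms: none
Why: Acid-catalysed cyclodehydration as in the last stage of a Baker–Venkataraman flavone synthesis: the only free phenol, at C2 of ring A, adds to the ring B ketone (6-exo-trig hemiketal formation) and loss of water gives the pyranone ring C, the anhydrous weak acid being chosen so that the C5 MOM ether survives until closure and the isomeric 6-substituted flavone cannot form.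

Step 13
Reactants: 26 the tetrakis-MOM flavonol of step 12
Product: 27 Broussoflavonol E, 3,5,7-trihydroxy-2-[8-hydroxy-2,2-dimethyl-5-(3-methylbut-2-enyl)chroman-6-yl]-8-(2-methylbut-3-en-2-yl)-4H-chromen-4-one
Conditions: 3 M HCl, MeOH/THF, 40 °C
Reagents that add atoms: none
Why: Acid-catalysed acetal exchange with methanol removes the four MOM groups as dimethoxymethane under conditions mild enough that the prenyl and 1,1-dimethylallyl alkenes should neither add HCl nor cyclise onto a neighbouring phenol.

**Compound list**

1 | tetronic acid (furan-2,4(3H,5H)-dione) | O=C1CC(=O)CO1 | starting material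
2 | 2-methylbut-3-en-2-ol | CC(C)(O)C=C | starting material
3 | 4-hydroxy-3-(3-methylbut-2-enyl)furan-2(5H)-one | O=C1OCC(O)=C1CC=C(C)C | intermediate (not isolated)
4 | 2,2-dimethyl-2,3,4,7-tetrahydro-5H-furo[3,4-b]pyran-5-one | O=C1OCC2=C1CCC(C)(C)O2 | intermediate
5 | allylmagnesium bromide | C=CC[Mg]Br | starting material
6 | 2,2-dimethyl-5-(prop-2-enyl)-2,3,4,7-tetrahydro-5H-furo[3,4-b]pyran-5-ol (racemic lactol) | C=CCC1(O)OCC2=C1CCC(C)(C)O2 | intermediate (not isolated)
7 | 2,2-dimethyl-5-(prop-2-enyl)-3,4-dihydro-2H-furo[3,4-b]pyran | C=CCc1occ2OC(C)(C)CCc12 | intermediate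
8 | methyl propiolate | C#CC(=O)OC | starting material
9 | methyl 5-allyl-2,2-dimethyl-3,4,5,8-tetrahydro-2H-5,8-epoxychromene-6-carboxylate (racemic) | C=CCC12OC(C=C1C(=O)OC)C1=C2CCC(C)(C)O1 | intermediate (not isolated)
10 | methyl 8-hydroxy-2,2-dimethyl-5-(prop-2-enyl)chroman-6-carboxylate | COC(=O)c1cc(O)c2OC(C)(C)CCc2c1CC=C | intermediate
11 | 2-methylbut-2-ene | CC=C(C)C | starting material
12 | methyl 8-hydroxy-2,2-dimethyl-5-(3-methylbut-2-enyl)chroman-6-carboxylate | COC(=O)c1cc(O)c2OC(C)(C)CCc2c1CC=C(C)C | intermediate
13 | methyl 8-(methoxymethoxy)-2,2-dimethyl-5-(3-methylbut-2-enyl)chroman-6-carboxylate | COC(=O)c1cc(OCOC)c2OC(C)(C)CCc2c1CC=C(C)C | intermediate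
14 | 2,4,6-trihydroxyacetophenone | CC(=O)c1c(O)cc(O)cc1O | starting material
15 | 3-methylbut-2-en-1-ol | CC(C)=CCO | starting material
16 | 1-[2,6-dihydroxy-4-(3-methylbut-2-enyloxy)phenyl]ethanone | CC(=O)c1c(O)cc(OCC=C(C)C)cc1O | intermediate
17 | 4-acetyl-3,5-dihydroxy-6-(2-methylbut-3-en-2-yl)cyclohexa-2,4-dien-1-one (racemic) | CC(=O)C1=C(O)C(C(C)(C)C=C)C(=O)C=C1O | intermediate (not isolated)
18 | 1-[2,4,6-trihydroxy-3-(2-methylbut-3-en-2-yl)phenyl]ethanone | CC(=O)c1c(O)cc(O)c(C(C)(C)C=C)c1O | intermediate
19 | 1-[2-hydroxy-4,6-bis(methoxymethoxy)-3-(2-methylbut-3-en-2-yl)phenyl]ethanone | CC(=O)c1c(OCOC)cc(OCOC)c(C(C)(C)C=C)c1O | intermediate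
20 | trimethylsilyl enol ether of 19 with the C2 phenol also silylated | C=C(O[Si](C)(C)C)c1c(OCOC)cc(OCOC)c(C(C)(C)C=C)c1O[Si](C)(C)C | intermediate (not isolated)
21 | 1-[4,6-bis(methoxymethoxy)-3-(2-methylbut-3-en-2-yl)-2-(trimethylsilyloxy)phenyl]-2-(trimethylsilyloxy)ethanone | C[Si](C)(C)OCC(=O)c1c(OCOC)cc(OCOC)c(C(C)(C)C=C)c1O[Si](C)(C)C | intermediate (not isolated)
22 | 2-hydroxy-1-[2-hydroxy-4,6-bis(methoxymethoxy)-3-(2-methylbut-3-en-2-yl)phenyl]ethanone | OCC(=O)c1c(OCOC)cc(OCOC)c(C(C)(C)C=C)c1O | intermediate
23 | 1-[2-hydroxy-4,6-bis(methoxymethoxy)-3-(2-methylbut-3-en-2-yl)phenyl]-2-(methoxymethoxy)ethanone | COCOCC(=O)c1c(OCOC)cc(OCOC)c(C(C)(C)C=C)c1O | intermediate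
24 | 1-[2-hydroxy-4,6-bis(methoxymethoxy)-3-(2-methylbut-3-en-2-yl)phenyl]-2-(methoxymethoxy)-3-[8-(methoxymethoxy)-2,2-dimethyl-5-(3-methylbut-2-enyl)chroman-6-yl]propane-1,3-dione (racemic) | COCOC(C(=O)c1c(OCOC)cc(OCOC)c(C(C)(C)C=C)c1O)C(=O)c1cc(OCOC)c2OC(C)(C)CCc2c1CC=C(C)C | intermediate
25 | 2-hydroxy-3,5,7-tris(methoxymethoxy)-2-[8-(methoxymethoxy)-2,2-dimethyl-5-(3-methylbut-2-enyl)chroman-6-yl]-8-(2-methylbut-3-en-2-yl)chroman-4-one (racemic, mixture of diastereomers) | C=CC(C)(C)c1c(OCOC)cc(OCOC)c2C(=O)C(OCOC)C(O)(c3cc(OCOC)c4c(c3CC=C(C)C)CCC(C)(C)O4)Oc12 | intermediate (not isolated)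
26 | 3,5,7-tris(methoxymethoxy)-2-[8-(methoxymethoxy)-2,2-dimethyl-5-(3-methylbut-2-enyl)chroman-6-yl]-8-(2-methylbut-3-en-2-yl)-4H-chromen-4-one | C=CC(C)(C)c1c(OCOC)cc(OCOC)c2c(=O)c(OCOC)c(-c3cc(OCOC)c4c(c3CC=C(C)C)CCC(C)(C)O4)oc12 | intermediate
27 | Broussoflavonol E | C=CC(C)(C)c1c(O)cc(O)c2c(=O)c(O)c(-c3cc(O)c4c(c3CC=C(C)C)CCC(C)(C)O4)oc12 | target

**Step count and risks**

Total steps: 13. Longest linear sequence: 8 steps (steps 1–5 and 11–13 from tetronic acid; equally steps 6–13 from 2,4,6-trihydroxyacetophenone).

Steps most likely to fail: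

Step 3. The cycloaddition with the mono-activated alkyne may be slower than the loss of the acid- and air-sensitive alkoxyfuran, which can hydrolyse at its enol ether, autoxidise, or add through its free ring carbon to the alkyne in an open-chain conjugate addition. Fallback: starting from 7, the far more reactive dienophile propynal (same polarisation, CH2Cl2, 0 °C to rt) should give, after the same bridge opening, 8-hydroxy-2,2-dimethyl-5-(prop-2-enyl)chroman-6-carbaldehyde F1. Pinnick oxidation (NaClO2, NaH2PO4, excess 2-methylbut-2-ene as hypochlorite scavenger, t-BuOH/H2O) would give 8-hydroxy-2,2-dimethyl-5-(prop-2-enyl)chroman-6-carboxylic acid F2. Esterification with Me3SiCHN2 in MeOH/PhMe returns to the route at 10.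

Step 11. The C-acylation may stall or revert, because the ester carbonyl is deactivated by the para ring oxygen and shielded by the ortho prenyl group while the alpha-alkoxy enolate is itself hindered. Fallback: starting from 13, saponification (LiOH, THF/MeOH/H2O, 60 °C) gives 8-(methoxymethoxy)-2,2-dimethyl-5-(3-methylbut-2-enyl)chroman-6-carboxylic acid F3. Neutral activation with 1-chloro-N,N,2-trimethylprop-1-en-1-amine (CH2Cl2, 0 °C) gives 8-(methoxymethoxy)-2,2-dimethyl-5-(3-methylbut-2-enyl)chroman-6-carbonyl chloride F4. This acid chloride acylates the lithium dianion of 23 (LiN(SiMe3)2, THF, −78 °C) irreversibly at carbon and returns to the route at 24.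

Step 7. At the temperature of the rearrangement the newly formed ortho-(1,1-dimethylallyl)phenol may cyclise onto its own vinyl group or rearrange further before it is isolated. Fallback: starting from 16, the rearrangement is run in Ac2O with NaOAc and PhNEt2 at reflux, so that every phenol is acetylated as it forms, giving 2-acetyl-4-(2-methylbut-3-en-2-yl)benzene-1,3,5-triyl triacetate F5. Methanolysis (K2CO3, MeOH, 0 °C) returns to the route at 18.

**Further compounds**

F1 | step 3 | 8-hydroxy-2,2-dimethyl-5-(prop-2-enyl)chroman-6-carbaldehyde | O=Cc1cc(O)c2OC(C)(C)CCc2c1CC=C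
F2 | step 3 | 8-hydroxy-2,2-dimethyl-5-(prop-2-enyl)chroman-6-carboxylic acid | OC(=O)c1cc(O)c2OC(C)(C)CCc2c1CC=C
F3 | step 11 | 8-(methoxymethoxy)-2,2-dimethyl-5-(3-methylbut-2-enyl)chroman-6-carboxylic acid | OC(=O)c1cc(OCOC)c2OC(C)(C)CCc2c1CC=C(C)C
F4 | step 11 | 8-(methoxymethoxy)-2,2-dimethyl-5-(3-methylbut-2-enyl)chroman-6-carbonyl chloride | O=C(Cl)c1cc(OCOC)c2OC(C)(C)CCc2c1CC=C(C)C
F5 | step 7 | 2-acetyl-4-(2-methylbut-3-en-2-yl)benzene-1,3,5-triyl triacetate | CC(=O)c1c(OC(C)=O)cc(OC(C)=O)c(C(C)(C)C=C)c1OC(C)=O
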